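**Strategy.** Ring C is disconnected at C2–C3 and O1–C2. The feature used is that C3 carries oxygen and must bond to the ring B acyl carbon (C2), while the ring A oxygen that becomes O1 can hold that same acyl group as a phenolic ester, within reach of the α-carbon through a six-membered cyclic transition state. One base-mediated operation moves the aroyl group from oxygen to carbon and closes the pyranone, delivering the C3 oxygen as an ester that can be removed alone before sulfation. The precursor is a ring A acetophenone carrying the O-benzylvanilloyl group twice, on the phenol and on the α-oxygen, with benzyl ethers on the future 5- and 4'-oxygens.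

Key step: step 6

Assumption: the target is drawn as the free hydrogen sulfate; such monoesters are handled as salts, so 14 and 15 are written as neutral acids but would be kept as trialkylammonium (or, after ion exchange, potassium) salts, and brief contact with a cold H-form cation-exchange resin would liberate the free acid if needed.

Step 1
Reactants: 1 vanillic acid (4-hydroxy-3-methoxybenzoic acid); 2 benzyl bromide
Product: 3 4-(benzyloxy)-3-methoxybenzoic acid
Conditions: BnBr (1.2 equiv), NaOH (2.5 equiv), EtOH/H2O, reflux; then aq HCl to pH 2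
Reagents that add atoms: benzyl bromide (compound 2, listed above), BrCc1ccccc1
Why: Williamson ether synthesis on the dianion; in the protic medium the phenoxide is far more nucleophilic than the hydrogen-bonded carboxylate, so alkylation should occur on the 4-oxygen.

Step 2
Reactants: 4 1-(2,6-dihydroxy-4-methoxyphenyl)ethanone (2',6'-dihydroxy-4'-methoxyacetophenone); 2 benzyl bromide
Product: 5 1-[2-(benzyloxy)-6-hydroxy-4-methoxyphenyl]ethanone
Conditions: BnBr (1.05 equiv), K2CO3 (1.1 equiv), acetone, reflux
Reagents that add atoms: benzyl bromide (compound 2, listed above), BrCc1ccccc1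
Why: Williamson monoalkylation of two equivalent hydroxyls; once one is benzylated the other is held in a strong hydrogen bond to the ketone and is much less nucleophilic, so the reaction should stop at the monoether.

Step 3
Reactants: 3 4-(benzyloxy)-3-methoxybenzoic acid; 5 1-[2-(benzyloxy)-6-hydroxy-4-methoxyphenyl]ethanone
Product: 7 2-acetyl-3-(benzyloxy)-5-methoxyphenyl 4-(benzyloxy)-3-methoxybenzoate, via 4-(benzyloxy)-3-methoxybenzoyl chloride 6 (not isolated)
Conditions: 3, (COCl)2, DMF (cat.), CH2Cl2, 0 °C to rt, evaporate; then 5, pyridine, DMAP (cat.), CH2Cl2, 0 °C to rt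
Reagents that add atoms: none
Why: DMF-catalysed acid chloride formation followed by DMAP-catalysed O-acylation, the standard way to esterify a chelated ortho-acyl phenol; masking the phenol here also prevents benzofuranone formation once the α-carbon carries a leaving group.

Step 4
Reactants: 7 2-acetyl-3-(benzyloxy)-5-methoxyphenyl 4-(benzyloxy)-3-methoxybenzoate
Product: 8 3-(benzyloxy)-2-(bromoacetyl)-5-methoxyphenyl 4-(benzyloxy)-3-methoxybenzoate
Conditions: CuBr2 (2.1 equiv), EtOAc/CHCl3 1:1, reflux
Reagents that add atoms: CuBr2 (copper dibromide), Br[Cu]Br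
Why: Heterogeneous α-bromination of an aryl methyl ketone through its copper-bound enol; CuBr2 is known to brominate the side chain of alkoxy- and hydroxyacetophenones in preference to the electron-rich ring, and it stops cleanly at the monobromide.

Step 5
Reactants: 8 3-(benzyloxy)-2-(bromoacetyl)-5-methoxyphenyl 4-(benzyloxy)-3-methoxybenzoate; 3 4-(benzyloxy)-3-methoxybenzoic acid
Product: 9 3-(benzyloxy)-2-({[4-(benzyloxy)-3-methoxybenzoyl]oxy}acetyl)-5-methoxyphenyl 4-(benzyloxy)-3-methoxybenzoate
Conditions: 3 (1.2 equiv), KHCO3 (1.5 equiv), DMF, rt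
Reagents that add atoms: none
Why: SN2 displacement of a phenacyl bromide by a carboxylate (phenacyl ester formation); hydrogen carbonate is too weak a base to enolise the ketone, so the phenolic ester should remain untouched until the next step.

Step 6
Reactants: 9 3-(benzyloxy)-2-({[4-(benzyloxy)-3-methoxybenzoyl]oxy}acetyl)-5-methoxyphenyl 4-(benzyloxy)-3-methoxybenzoate
Product: 12 5-(benzyloxy)-2-[4-(benzyloxy)-3-methoxyphenyl]-7-methoxy-4-oxo-4H-chromen-3-yl 4-(benzyloxy)-3-methoxybenzoate, via 2-aroyloxy-1,3-diketone 10 (not isolated), via 2-hydroxyflavanone hemiketal 11 (not isolated)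
Conditions: K2CO3 (anhydrous, 4 equiv), pyridine, 90 °C
Reagents that add atoms: none
Why: Carbonate in hot pyridine deprotonates the α-methylene, which is acidified by the ketone and its acyloxy substituent, and the enolate carbon attacks the carbonyl of the ring A phenolic ester through a six-membered cyclic transition state; collapse of the tetrahedral intermediate forms C2–C3 and releases the phenoxide of diketone 10. This is the Baker–Venkataraman rearrangement in its ω-acyloxy variant, the established entry to 3-acyloxyflavones. The phenoxide then adds to the new aryl ketone in a 6-exo-trig closure that forms O1–C2 and ring C as hemiketal 11, and base-mediated loss of water across C2–C3 (E1cB, driven by formation of the conjugated 4-pyranone) should give 12. No stereocenter remains in 12; those of 10 and 11 are transient and need no control. The step needs the phenolic aroyl group to move and the α-aroyl group to stay: the enolate carbon can reach only the phenolic ester carbonyl through a six-membered ring, whereas attack on the α-ester would need a three-membered one, and because both esters carry the same aroyl group any oxygen-to-oxygen acyl exchange is degenerate. Anhydrous conditions are needed so that neither ester is hydrolysed before the transfer.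

Step 7
Reactants: 12 5-(benzyloxy)-2-[4-(benzyloxy)-3-methoxyphenyl]-7-methoxy-4-oxo-4H-chromen-3-yl 4-(benzyloxy)-3-methoxybenzoate
Product: 13 5-(benzyloxy)-2-[4-(benzyloxy)-3-methoxyphenyl]-3-hydroxy-7-methoxy-4H-chromen-4-one
Conditions: K2CO3, MeOH/THF 1:1, 0 °C to rt
Reagents that add atoms: none
Why: Base-catalysed methanolysis (transesterification); the C3 ester is the ester of an acidic enol with a stabilised flavonolate leaving group and is the only ester present, while the benzyl and methyl ethers are inert.

Step 8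
Reactants: 13 5-(benzyloxy)-2-[4-(benzyloxy)-3-methoxyphenyl]-3-hydroxy-7-methoxy-4H-chromen-4-one
Product: 14 5-(benzyloxy)-2-[4-(benzyloxy)-3-methoxyphenyl]-7-methoxy-4-oxo-4H-chromen-3-yl hydrogen sulfate
Conditions: SO3·NMe3 (5 equiv), Et3N (3 equiv), DMF, 60 °C
Reagents that add atoms: sulfur trioxide–trimethylamine complex, C[N+](C)(C)S(=O)(=O)[O-]
Why: O-sulfonation of a hydroxyl by an amine–SO3 complex; the 3-hydroxyl is the only free one because the 5- and 4'-oxygens are benzylated, and the amine keeps the acid-labile monoester as its ammonium salt.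

Step 9
Reactants: 14 5-(benzyloxy)-2-[4-(benzyloxy)-3-methoxyphenyl]-7-methoxy-4-oxo-4H-chromen-3-yl hydrogen sulfate
Product: 15 rhamnazin 3-O-sulfate (5-hydroxy-2-(4-hydroxy-3-methoxyphenyl)-7-methoxy-4-oxo-4H-chromen-3-yl hydrogen sulfate)
Conditions: H2 (1 atm), 10% Pd/C, MeOH/THF 1:1, rt (14 charged as its trialkylammonium salt)
Reagents that add atoms: none
Why: Catalytic hydrogenolysis of two aryl benzyl ethers; the sulfate monoester salt is not reduced, the near-neutral medium should prevent solvolytic loss of SO3, and stopping at two equivalents of hydrogen should leave the chromone C2–C3 double bond intact.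

**Compound list**

1 | vanillic acid (4-hydroxy-3-methoxybenzoic acid) | COc1cc(C(=O)O)ccc1O | starting material
2 | benzyl bromide | BrCc1ccccc1 | starting material
3 | 4-(benzyloxy)-3-methoxybenzoic acid | COc1cc(C(=O)O)ccc1OCc1ccccc1 | intermediate
4 | 1-(2,6-dihydroxy-4-methoxyphenyl)ethanone (2',6'-dihydroxy-4'-methoxyacetophenone) | CC(=O)c1c(O)cc(OC)cc1O | starting material
5 | 1-[2-(benzyloxy)-6-hydroxy-4-methoxyphenyl]ethanone | CC(=O)c1c(O)cc(OC)cc1OCc1ccccc1 | intermediate
6 | 4-(benzyloxy)-3-methoxybenzoyl chloride (formed in the flask, not isolated) | COc1cc(C(=O)Cl)ccc1OCc1ccccc1 | intermediate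
7 | 2-acetyl-3-(benzyloxy)-5-methoxyphenyl 4-(benzyloxy)-3-methoxybenzoate | COc1cc(OCc2ccccc2)c(C(C)=O)c(OC(=O)c2ccc(OCc3ccccc3)c(OC)c2)c1 | intermediate
8 | 3-(benzyloxy)-2-(bromoacetyl)-5-methoxyphenyl 4-(benzyloxy)-3-methoxybenzoate | COc1cc(OCc2ccccc2)c(C(=O)CBr)c(OC(=O)c2ccc(OCc3ccccc3)c(OC)c2)c1 | intermediate
9 | 3-(benzyloxy)-2-({[4-(benzyloxy)-3-methoxybenzoyl]oxy}acetyl)-5-methoxyphenyl 4-(benzyloxy)-3-methoxybenzoate | COc1cc(OCc2ccccc2)c(C(=O)COC(=O)c2ccc(OCc3ccccc3)c(OC)c2)c(OC(=O)c2ccc(OCc3ccccc3)c(OC)c2)c1 | intermediate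
10 | 1-[2-(benzyloxy)-6-hydroxy-4-methoxyphenyl]-3-[4-(benzyloxy)-3-methoxyphenyl]-1,3-dioxopropan-2-yl 4-(benzyloxy)-3-methoxybenzoate (racemic, enolisable; formed in the flask, not isolated) | COc1cc(O)c(C(=O)C(OC(=O)c2ccc(OCc3ccccc3)c(OC)c2)C(=O)c2ccc(OCc3ccccc3)c(OC)c2)c(OCc2ccccc2)c1 | intermediate
11 | 5-(benzyloxy)-2-[4-(benzyloxy)-3-methoxyphenyl]-2-hydroxy-7-methoxy-4-oxo-3,4-dihydro-2H-chromen-3-yl 4-(benzyloxy)-3-methoxybenzoate (mixture of racemic diastereomers; formed in the flask, not isolated) | COc1cc(OCc2ccccc2)c2c(c1)OC(O)(c1ccc(OCc3ccccc3)c(OC)c1)C(OC(=O)c1ccc(OCc3ccccc3)c(OC)c1)C2=O | intermediate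
12 | 5-(benzyloxy)-2-[4-(benzyloxy)-3-methoxyphenyl]-7-methoxy-4-oxo-4H-chromen-3-yl 4-(benzyloxy)-3-methoxybenzoate | COc1cc(OCc2ccccc2)c2c(=O)c(OC(=O)c3ccc(OCc4ccccc4)c(OC)c3)c(-c3ccc(OCc4ccccc4)c(OC)c3)oc2c1 | intermediate
13 | 5-(benzyloxy)-2-[4-(benzyloxy)-3-methoxyphenyl]-3-hydroxy-7-methoxy-4H-chromen-4-one | COc1cc(OCc2ccccc2)c2c(=O)c(O)c(-c3ccc(OCc4ccccc4)c(OC)c3)oc2c1 | intermediate
14 | 5-(benzyloxy)-2-[4-(benzyloxy)-3-methoxyphenyl]-7-methoxy-4-oxo-4H-chromen-3-yl hydrogen sulfate | COc1cc(OCc2ccccc2)c2c(=O)c(OS(=O)(=O)O)c(-c3ccc(OCc4ccccc4)c(OC)c3)oc2c1 | intermediate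
15 | rhamnazin 3-O-sulfate (5-hydroxy-2-(4-hydroxy-3-methoxyphenyl)-7-methoxy-4-oxo-4H-chromen-3-yl hydrogen sulfate; no stereocenters) | COc1cc(O)c2c(=O)c(OS(=O)(=O)O)c(-c3ccc(O)c(OC)c3)oc2c1 | target

**Step count.** Total: 9 steps. Longest linear sequence: 8 steps (from 1 through steps 1 and 3–9, or from 4 through steps 2–9).

**Steps most likely to fail**

Step 6. The aroyl transfer may be overtaken by loss of an ester (adventitious water, or acyl capture by pyridine). The phenoxide freed in that way can displace the α-carboxylate and contract to a five-membered benzofuranone, and dehydration of the hemiketal may stall. The fallback builds the flavone first and oxidises C3 afterwards. Setting out from 7, the classical Baker–Venkataraman rearrangement (KOH, pyridine, 50 °C) should give 1-[2-(benzyloxy)-6-hydroxy-4-methoxyphenyl]-3-[4-(benzyloxy)-3-methoxyphenyl]propane-1,3-dione F1. Mild cyclodehydration (NaOAc, AcOH, 100 °C) should give the flavone 5-(benzyloxy)-2-[4-(benzyloxy)-3-methoxyphenyl]-7-methoxy-4H-chromen-4-one F2. Epoxidation of its C2–C3 double bond with dimethyldioxirane (acetone/CH2Cl2, 0 °C) should give the racemic, cis-fused 2,3-epoxide 6-(benzyloxy)-1a-[4-(benzyloxy)-3-methoxyphenyl]-4-methoxy-1a,7a-dihydro-7H-oxireno[2,3-b]chromen-7-one F3. Catalytic p-TsOH (CHCl3, rt) should isomerise F3 to the flavonol, and the fallback comes back to the route at 13.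

Step 4. Electrophilic bromination of the electron-rich ring A, over-bromination of the side chain, or HBr-mediated loss of the benzyl ether ortho to the ketone may compete. The fallback fixes the site of bromination by first forming the enol ether. Setting out from 7, soft enolisation (TMSOTf, Et3N, CH2Cl2, 0 °C) should give the silyl enol ether 3-(benzyloxy)-5-methoxy-2-{1-[(trimethylsilyl)oxy]ethenyl}phenyl 4-(benzyloxy)-3-methoxybenzoate F4. N-Bromosuccinimide (THF, −78 to 0 °C) should then brominate only the enol carbon under acid-free conditions, and the fallback comes back to the route at 8.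

Step 8. Sulfonation of the hindered C3 hydroxyl, which is hydrogen-bonded to the C4 carbonyl, may be sluggish, and SO3 may be lost again during isolation of the monoester. The fallback introduces the sulfate as a neutral, chromatographable diester. Setting out from 13, 2,2,2-trichloroethyl chlorosulfate (Et3N, DMAP, THF, 0 °C to rt) should give 5-(benzyloxy)-2-[4-(benzyloxy)-3-methoxyphenyl]-7-methoxy-4-oxo-4H-chromen-3-yl 2,2,2-trichloroethyl sulfate F5. Reductive removal of the trichloroethyl group (Zn dust, HCO2NH4, MeOH, rt) should release the monoester as its ammonium salt, and the fallback comes back to the route at 14.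

**Further compounds**

F1 | step 6 | 1-[2-(benzyloxy)-6-hydroxy-4-methoxyphenyl]-3-[4-(benzyloxy)-3-methoxyphenyl]propane-1,3-dione | COc1cc(O)c(C(=O)CC(=O)c2ccc(OCc3ccccc3)c(OC)c2)c(OCc2ccccc2)c1
F2 | step 6 | 5-(benzyloxy)-2-[4-(benzyloxy)-3-methoxyphenyl]-7-methoxy-4H-chromen-4-one | COc1cc(OCc2ccccc2)c2c(=O)cc(-c3ccc(OCc4ccccc4)c(OC)c3)oc2c1
F3 | step 6 | 6-(benzyloxy)-1a-[4-(benzyloxy)-3-methoxyphenyl]-4-methoxy-1a,7a-dihydro-7H-oxireno[2,3-b]chromen-7-one (racemic, cis-fused epoxide) | COc1cc(OCc2ccccc2)c2c(c1)OC1(c3ccc(OCc4ccccc4)c(OC)c3)OC1C2=O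
F4 | step 4 | 3-(benzyloxy)-5-methoxy-2-{1-[(trimethylsilyl)oxy]ethenyl}phenyl 4-(benzyloxy)-3-methoxybenzoate | COc1cc(OCc2ccccc2)c(C(=C)O[Si](C)(C)C)c(OC(=O)c2ccc(OCc3ccccc3)c(OC)c2)c1
F5 | step 8 | 5-(benzyloxy)-2-[4-(benzyloxy)-3-methoxyphenyl]-7-methoxy-4-oxo-4H-chromen-3-yl 2,2,2-trichloroethyl sulfate | COc1cc(OCc2ccccc2)c2c(=O)c(OS(=O)(=O)OCC(Cl)(Cl)Cl)c(-c3ccc(OCc4ccccc4)c(OC)c3)oc2c1
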